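**Plan**
- Cuts: the end game only removes two MOM groups, one silyl group and MeOH (C1 acetal → C1=C8a). Before that, the carbocycle of the quinone methide unit is opened at C8–C7, C6–C5 and C8–C8a, which also separates the two halves next to the CH2 bridge.
- Enabling feature: this ring is a 2-alkylresorcinol (O on C6 and C8, the CH2–aryl arm on C7 between them, Me on C5) fused to the pyran through C4a–C8a. A vinylketene (C8, C5, C4a, C8a) and an ynol ether (C7, C6) give exactly this pattern in a benzannulation.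
- Forward order: left pyran first (dihydropyranone → 4-acyl-6-methoxy-dihydropyran → α-diazo ketone 13). Right isochromane by oxa-Pictet–Spengler closure, then C7 propargylation and conversion to siloxyalkyne 32. 13 + 32 close the last ring; deprotection follows.
- Stereochemistry: left C3/C4 from ethyl (R)-3-hydroxybutanoate by anti-selective Fráter–Seebach methylation. Right C4′ by SN2 opening of (2S,3S)-2,3-dimethyloxirane, right C3′ by oxidation and Felkin–Anh reduction.

Key step: step 19

Remark: the acetal carbon (C6 of the dihydropyran, later C1 of the left isochromene unit) and the sp3 carbons that exist only in transient intermediates 7, 34 and 36 are carried as epimer mixtures and written without configuration, because all of them end as sp2 carbons.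

**Left unit**

Step 1
Reactants: 1 ethyl (R)-3-hydroxybutanoate
Product: 3 ethyl (2R,3R)-3-hydroxy-2-methylbutanoate, via dilithium dianion 2 (not isolated)
Conditions: LiN(i-Pr)2 (2.2 equiv), THF, −50 → −20 °C; MeI, DMPU, −78 → −20 °C
Reagents that add atoms: iodomethane, CI
Why: Fráter–Seebach alkylation, in which the chelated dilithium alkoxide–enolate should be methylated anti to the carbinol substituent, so that the existing (R) centre sets C2 as (R).

Step 2
Reactants: 3 ethyl (2R,3R)-3-hydroxy-2-methylbutanoate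
Product: 4 (2R,3R)-3-hydroxy-N-methoxy-N,2-dimethylbutanamide
Conditions: MeNH(OMe)·HCl, i-PrMgCl, THF, −20 → 0 °C
Reagents that add atoms: N,O-dimethylhydroxylamine hydrochloride, CNOC.Cl
Why: Weinreb amide formation by aminolysis of the ester with the magnesium amide, which is non-enolising at low temperature and should leave the α-centre untouched.

Step 3
Reactants: 4 (2R,3R)-3-hydroxy-N-methoxy-N,2-dimethylbutanamide
Product: 5 (4R,5R)-5-hydroxy-4-methylhex-1-yn-3-one
Conditions: HC≡CMgBr (3.5 equiv), THF, −78 → 0 °C; inverse quench into cold aq NaHSO4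
Reagents that add atoms: ethynylmagnesium bromide, C#C[Mg]Br
Why: Alkynyl Grignard addition to a Weinreb amide stops at the ketone through the chelated tetrahedral intermediate, with the excess reagent covering the free hydroxyl.

Step 4
Reactants: 5 (4R,5R)-5-hydroxy-4-methylhex-1-yn-3-one
Product: 6 (2R,3R)-2,3-dimethyl-2,3-dihydro-4H-pyran-4-one
Conditions: AgOTf (10 mol %), CH2Cl2, 23 °C
Reagents that add atoms: none
Why: π-Acid-catalysed 6-endo-dig oxa-Michael cyclisation of a β-hydroxy ynone should give the dihydropyranone, and its 2,3-trans isomer is also the thermodynamic one, so the α-centre is not at risk.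

Step 5
Reactants: 6 (2R,3R)-2,3-dimethyl-2,3-dihydro-4H-pyran-4-one
Product: 8 1-[(2R,3S)-6-methoxy-2,3-dimethyl-3,6-dihydro-2H-pyran-4-yl]ethan-1-one, via carbinol 7 (not isolated)
Conditions: CH2=CHOEt, t-BuLi, THF, −78 → 0 °C; 6, −78 °C; H2O; then crude 7, CSA (5 mol %), MeOH/H2O (50:1), 0 → 23 °C
Reagents that add atoms: ethyl vinyl ether, C=COCC; methanol, CO; water, O
Why: 1,2-Addition of 1-ethoxyvinyllithium (acyl anion equivalent) to the vinylogous ester, then acid-catalysed allylic transposition of Ferrier/Stork–Danheiser type with capture of the ring oxocarbenium ion by methanol at C6 and hydrolysis of the enol ether; C2 and C3 are untouched, and the change of the C3 descriptor from R to S is only a CIP priority effect.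

Step 6
Reactants: 8 1-[(2R,3S)-6-methoxy-2,3-dimethyl-3,6-dihydro-2H-pyran-4-yl]ethan-1-one
Product: 10 1-[(2R,3S)-6-methoxy-2,3-dimethyl-3,6-dihydro-2H-pyran-4-yl]propan-1-one, via lithium enolate 9 (not isolated)
Conditions: LiN(SiMe3)2 (1.05 equiv), THF, −78 °C; MeI, DMPU, −78 → −40 °C
Reagents that add atoms: iodomethane, CI
Why: Kinetic deprotonation of the methyl ketone at its only α′ position and C-methylation of the lithium enolate (enolate alkylation); the allylic C3–H is not acidic.

Step 7
Reactants: 10 1-[(2R,3S)-6-methoxy-2,3-dimethyl-3,6-dihydro-2H-pyran-4-yl]propan-1-one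
Product: 13 2-diazo-1-[(2R,3S)-6-methoxy-2,3-dimethyl-3,6-dihydro-2H-pyran-4-yl]propan-1-one, via lithium enolate 11 (not isolated), via trifluoroacetyl diketone 12 (not isolated)
Conditions: LiN(SiMe3)2, THF, −78 °C; CF3CO2CH2CF3; then MsN3, Et3N, H2O (1 equiv), MeCN, 23 °C
Reagents that add atoms: methanesulfonyl azide, CS(=O)(=O)N=[N+]=[N-]
Why: Detrifluoroacetylative diazo transfer (Regitz-type): the kinetic enolate is trifluoroacetylated and the activated 1,3-diketone takes up the diazo group with loss of the trifluoroacetyl group, under conditions mild enough for the allylic acetal.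

**Right unit**

Step 8
Reactants: 14 1-bromo-3,5-dimethoxybenzene
Product: 16 2-bromo-4,6-dimethoxybenzaldehyde, via iminium salt 15 (not isolated)
Conditions: POCl3, DMF, 0 → 90 °C; then aq NaOAc
Reagents that add atoms: N,N-dimethylformamide, CN(C)C=O; water, O
Why: Vilsmeier–Haack formylation is expected ortho to bromine (ortho/para to the two methoxy groups); the isomer formylated between the methoxy groups should be a separable minor product.

Step 9
Reactants: 16 2-bromo-4,6-dimethoxybenzaldehyde
Product: 17 1-bromo-3,5-dimethoxy-2-methylbenzene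
Conditions: Et3SiH (3 equiv), CF3CO2H, CH2Cl2, 0 → 23 °C
Reagents that add atoms: none
Why: Ionic hydrogenation of an electron-rich benzaldehyde through the benzylic cation should give the methyl group without touching the aryl bromide.

Step 10
Reactants: 17 1-bromo-3,5-dimethoxy-2-methylbenzene; 18 (2S,3S)-2,3-dimethyloxirane
Product: 20 (2S,3S)-3-(3,5-dimethoxy-2-methylphenyl)butan-2-ol, via aryllithium 19 (not isolated)
Conditions: n-BuLi, THF, −78 °C; then 18, BF3·OEt2, −78 °C
Reagents that add atoms: none
Why: Bromine–lithium exchange and BF3-promoted SN2 opening of the trans-epoxide with inversion at the attacked carbon set the benzylic centre as (S); the carbinol centre is still (S) and is corrected in steps 11 and 12.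

Step 11
Reactants: 20 (2S,3S)-3-(3,5-dimethoxy-2-methylphenyl)butan-2-ol
Product: 21 (3S)-3-(3,5-dimethoxy-2-methylphenyl)butan-2-one
Conditions: Dess–Martin periodinane, NaHCO3, CH2Cl2, 0 → 23 °C
Reagents that add atoms: none
Why: Dess–Martin oxidation under buffered, non-enolising conditions should give the α-aryl ketone without epimerising the benzylic centre.

Step 12
Reactants: 21 (3S)-3-(3,5-dimethoxy-2-methylphenyl)butan-2-one
Product: 22 (2R,3S)-3-(3,5-dimethoxy-2-methylphenyl)butan-2-ol
Conditions: LiBH(s-Bu)3, THF, −78 °C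
Reagents that add atoms: none
Why: Felkin–Anh reduction, with the bulky hydride attacking anti to the aryl group, should give the (2R,3S) alcohol, the relative configuration that becomes the trans-3,4-dimethyl ring.

Step 13
Reactants: 22 (2R,3S)-3-(3,5-dimethoxy-2-methylphenyl)butan-2-ol
Product: 23 (3R,4S)-6,8-dimethoxy-3,4,5-trimethylisochromane
Conditions: CH2(OMe)2 (1.5 equiv), BF3·OEt2, CH2Cl2, 0 → 23 °C
Reagents that add atoms: dimethoxymethane, COCOC
Why: Oxa-Pictet–Spengler cyclisation, in which the alkoxymethyl oxocarbenium ion closes at the only free ortho position (ortho/para to the methoxy groups); no stereocentre is involved.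

Step 14
Reactants: 23 (3R,4S)-6,8-dimethoxy-3,4,5-trimethylisochromane
Product: 24 (3R,4S)-3,4,5-trimethylisochromane-6,8-diol
Conditions: BBr3, CH2Cl2, −78 → 0 °C; then H2O
Reagents that add atoms: none
Why: BBr3 cleaves both aryl methyl ethers; should the benzylic ether also open, the o-hydroxybenzyl bromide is expected to reclose onto the secondary alcohol on work-up.

Step 15
Reactants: 24 (3R,4S)-3,4,5-trimethylisochromane-6,8-diol
Product: 25 (3R,4S)-6,8-bis(methoxymethoxy)-3,4,5-trimethylisochromane
Conditions: NaH, MOMCl, DMF, 0 °C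
Reagents that add atoms: chloromethyl methyl ether, COCCl
Why: Williamson alkylation of both phenoxides gives the bis-MOM ether, which serves as the double directing group in the next step.

Step 16
Reactants: 25 (3R,4S)-6,8-bis(methoxymethoxy)-3,4,5-trimethylisochromane
Product: 28 (3R,4S)-6,8-bis(methoxymethoxy)-3,4,5-trimethyl-7-[3-(trimethylsilyl)prop-2-yn-1-yl]isochromane, via aryllithium 26 (not isolated), via arylcopper 27 (not isolated)
Conditions: n-BuLi, THF, 0 °C; CuBr·SMe2, −40 °C; Me3SiC≡CCH2Br, −40 → 0 °C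
Reagents that add atoms: (3-bromoprop-1-yn-1-yl)trimethylsilane, C[Si](C)(C)C#CCBr
Why: Directed ortho-metalation at the only aromatic C–H (flanked by two OMOM groups), transmetalation to copper and SN2 alkylation; the silyl cap on the propargyl bromide suppresses SN2′ allene formation.

Step 17
Reactants: 28 (3R,4S)-6,8-bis(methoxymethoxy)-3,4,5-trimethyl-7-[3-(trimethylsilyl)prop-2-yn-1-yl]isochromane
Product: 29 (3R,4S)-6,8-bis(methoxymethoxy)-3,4,5-trimethyl-7-(prop-2-yn-1-yl)isochromane
Conditions: K2CO3 (cat.), MeOH, 0 → 23 °C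
Reagents that add atoms: none
Why: Carbonate-catalysed methanolysis of the C(sp)–Si bond is mild enough to avoid isomerisation of the benzylic alkyne.

Step 18
Reactants: 29 (3R,4S)-6,8-bis(methoxymethoxy)-3,4,5-trimethyl-7-(prop-2-yn-1-yl)isochromane
Product: 32 (3R,4S)-6,8-bis(methoxymethoxy)-3,4,5-trimethyl-7-{3-[(triisopropylsilyl)oxy]prop-2-yn-1-yl}isochromane, via lithium acetylide 30 (not isolated), via lithium ynolate 31 (not isolated)
Conditions: LiN(SiMe3)2, THF, −78 °C; t-BuOOLi (from t-BuOOH and LiN(SiMe3)2), −78 → 0 °C; i-Pr3SiOTf, −78 °C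
Reagents that add atoms: tert-butyl hydroperoxide, CC(C)(C)OO; triisopropylsilyl trifluoromethanesulfonate, CC(C)[Si](C(C)C)(C(C)C)OS(=O)(=O)C(F)(F)F
Why: Acetylide-to-ynolate oxidation with lithium tert-butylperoxide, then O-silylation of the ynolate by the bulky silyl triflate, is the standard access to 1-siloxyalkynes from terminal alkynes.

**Union and end game**

Step 19
Reactants: 13 2-diazo-1-[(2R,3S)-6-methoxy-2,3-dimethyl-3,6-dihydro-2H-pyran-4-yl]propan-1-one; 32 (3R,4S)-6,8-bis(methoxymethoxy)-3,4,5-trimethyl-7-{3-[(triisopropylsilyl)oxy]prop-2-yn-1-yl}isochromane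
Product: 37 (3R,4S)-7-{[(3R,4S)-6,8-bis(methoxymethoxy)-3,4,5-trimethylisochroman-7-yl]methyl}-1-methoxy-3,4,5-trimethyl-6-[(triisopropylsilyl)oxy]isochroman-8-ol, via vinylketene 33 (not isolated), via vinylcyclobutenone 34 (not isolated), via dienylketene 35 (not isolated), via cyclohexadienone 36 (not isolated)
Conditions: 32 (1.3 equiv), hν (350 nm), ClCH2CH2Cl, 23 °C; then 80 °C
Reagents that add atoms: none
Why: Irradiation causes Wolff rearrangement of 13 (1,2-shift of the dihydropyranyl group, loss of N2) to vinylketene 33, which adds across its ketene C=C to the siloxyalkyne in a [2+2] cycloaddition to give vinylcyclobutenone 34; on warming, conrotatory 4π ring opening gives dienylketene 35, disrotatory 6π electrocyclisation (new C8–C8a bond) gives cyclohexa-2,4-dienone 36, and tautomerisation gives phenol 37. The closest known reaction type is the Danheiser benzannulation in its diazo ketone variant with siloxyalkynes, which is established for alkenyl diazo ketones and for hexasubstituted arenes. The six-membered carbocycle, the only ring of the product that is formed, closes by thermal 6π electrocyclisation of the dienylketene; the four-membered ring of 34 is a transient that closes by [2+2] cycloaddition and reopens. No lasting stereocentre is created: C8a of 36 is aromatised, the acetal carbon remains an epimer mixture that ends sp2, and C3/C4 and C3′/C4′ are not enolisable under these neutral conditions and should be carried through unchanged. The step needs the regiochemistry that puts the arylmethyl-bearing carbon between the two oxygenated carbons (C7 between C6 and C8) and the methyl group on C5; this is secured by the polarisation of the partners (the nucleophilic β-carbon of the ynol ether bonds to the electrophilic ketene carbonyl carbon) and by the methyl group on the diazo carbon of 13. Chemoselectivity for the ynol ether over the MOM-protected arene, the acetals and the product phenol rests on the high nucleophilicity of the siloxyalkyne, used in slight excess so that the ketene is consumed before it can acylate 37.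

Step 20
Reactants: 37 (3R,4S)-7-{[(3R,4S)-6,8-bis(methoxymethoxy)-3,4,5-trimethylisochroman-7-yl]methyl}-1-methoxy-3,4,5-trimethyl-6-[(triisopropylsilyl)oxy]isochroman-8-ol
Product: 39 dicitrinone I, via quinone methide 38 (not isolated)
Conditions: Bu4NF, AcOH, THF, 0 °C; then 3 M HCl, MeOH, 40 °C
Reagents that add atoms: none
Why: Fluoride removes the aryl silyl ether and the resulting 1-methoxy-isochromane-6,8-diol should lose methanol to the vinylogous-acid quinone methide 38; methanolic HCl then cleaves both MOM acetals by transacetalisation, while the left unit survives as its benzopyrylium/methanol adduct and returns to the quinone methide on work-up.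

**Compound list**

1 | ethyl (R)-3-hydroxybutanoate | CCOC(=O)C[C@@H](C)O | starting material
2 | dilithium alkoxide–enolate of 1 | CCOC(O[Li])=C[C@@H](C)O[Li] | intermediate (not isolated)
3 | ethyl (2R,3R)-3-hydroxy-2-methylbutanoate | C[C@@H](O)[C@@H](C)C(=O)OCC | intermediate
4 | (2R,3R)-3-hydroxy-N-methoxy-N,2-dimethylbutanamide | C[C@@H](O)[C@@H](C)C(=O)N(C)OC | intermediate
5 | (4R,5R)-5-hydroxy-4-methylhex-1-yn-3-one | C[C@@H](O)[C@@H](C)C(=O)C#C | intermediate
6 | (2R,3R)-2,3-dimethyl-2,3-dihydro-4H-pyran-4-one | O=C1C=CO[C@H](C)[C@H]1C | intermediate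
7 | (2R,3R)-4-(1-ethoxyethenyl)-2,3-dimethyl-3,4-dihydro-2H-pyran-4-ol | C=C(OCC)C1(O)C=CO[C@H](C)[C@H]1C | intermediate (not isolated)
8 | 1-[(2R,3S)-6-methoxy-2,3-dimethyl-3,6-dihydro-2H-pyran-4-yl]ethan-1-one | CC(=O)C1=CC(OC)O[C@H](C)[C@H]1C | intermediate
9 | lithium enolate of 8 | [Li]OC(=C)C1=CC(OC)O[C@H](C)[C@H]1C | intermediate (not isolated)
10 | 1-[(2R,3S)-6-methoxy-2,3-dimethyl-3,6-dihydro-2H-pyran-4-yl]propan-1-one | CCC(=O)C1=CC(OC)O[C@H](C)[C@H]1C | intermediate
11 | lithium enolate of 10 | CC=C(O[Li])C1=CC(OC)O[C@H](C)[C@H]1C | intermediate (not isolated)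
12 | 4,4,4-trifluoro-1-[(2R,3S)-6-methoxy-2,3-dimethyl-3,6-dihydro-2H-pyran-4-yl]-2-methylbutane-1,3-dione | CC(C(=O)C(F)(F)F)C(=O)C1=CC(OC)O[C@H](C)[C@H]1C | intermediate (not isolated)
13 | 2-diazo-1-[(2R,3S)-6-methoxy-2,3-dimethyl-3,6-dihydro-2H-pyran-4-yl]propan-1-one | CC(=[N+]=[N-])C(=O)C1=CC(OC)O[C@H](C)[C@H]1C | intermediate
14 | 1-bromo-3,5-dimethoxybenzene | COc1cc(Br)cc(OC)c1 | starting material
15 | N-[(2-bromo-4,6-dimethoxyphenyl)methylidene]-N-methylmethanaminium chloride | C[N+](C)=Cc1c(Br)cc(OC)cc1OC.[Cl-] | intermediate (not isolated)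
16 | 2-bromo-4,6-dimethoxybenzaldehyde | O=Cc1c(Br)cc(OC)cc1OC | intermediate
17 | 1-bromo-3,5-dimethoxy-2-methylbenzene | Cc1c(Br)cc(OC)cc1OC | intermediate
18 | (2S,3S)-2,3-dimethyloxirane (trans-2,3-epoxybutane) | C[C@@H]1O[C@H]1C | starting material
19 | (3,5-dimethoxy-2-methylphenyl)lithium | [Li]c1cc(OC)cc(OC)c1C | intermediate (not isolated)
20 | (2S,3S)-3-(3,5-dimethoxy-2-methylphenyl)butan-2-ol | C[C@H](O)[C@@H](C)c1cc(OC)cc(OC)c1C | intermediate
21 | (3S)-3-(3,5-dimethoxy-2-methylphenyl)butan-2-one | CC(=O)[C@@H](C)c1cc(OC)cc(OC)c1C | intermediate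
22 | (2R,3S)-3-(3,5-dimethoxy-2-methylphenyl)butan-2-ol | C[C@@H](O)[C@@H](C)c1cc(OC)cc(OC)c1C | intermediate
23 | (3R,4S)-6,8-dimethoxy-3,4,5-trimethylisochromane | COc1cc(OC)c(C)c2c1CO[C@H](C)[C@H]2C | intermediate
24 | (3R,4S)-3,4,5-trimethylisochromane-6,8-diol | Oc1cc(O)c(C)c2c1CO[C@H](C)[C@H]2C | intermediate
25 | (3R,4S)-6,8-bis(methoxymethoxy)-3,4,5-trimethylisochromane | COCOc1cc(OCOC)c(C)c2c1CO[C@H](C)[C@H]2C | intermediate
26 | 7-lithio derivative of 25 | COCOc1c([Li])c(OCOC)c(C)c2c1CO[C@H](C)[C@H]2C | intermediate (not isolated)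
27 | 7-cuprio derivative of 25 | COCOc1c([Cu])c(OCOC)c(C)c2c1CO[C@H](C)[C@H]2C | intermediate (not isolated)
28 | (3R,4S)-6,8-bis(methoxymethoxy)-3,4,5-trimethyl-7-[3-(trimethylsilyl)prop-2-yn-1-yl]isochromane | COCOc1c(CC#C[Si](C)(C)C)c(OCOC)c(C)c2c1CO[C@H](C)[C@H]2C | intermediate
29 | (3R,4S)-6,8-bis(methoxymethoxy)-3,4,5-trimethyl-7-(prop-2-yn-1-yl)isochromane | COCOc1c(CC#C)c(OCOC)c(C)c2c1CO[C@H](C)[C@H]2C | intermediate
30 | lithium acetylide of 29 | COCOc1c(CC#C[Li])c(OCOC)c(C)c2c1CO[C@H](C)[C@H]2C | intermediate (not isolated)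
31 | lithium ynolate from 30 | COCOc1c(CC#CO[Li])c(OCOC)c(C)c2c1CO[C@H](C)[C@H]2C | intermediate (not isolated)
32 | (3R,4S)-6,8-bis(methoxymethoxy)-3,4,5-trimethyl-7-{3-[(triisopropylsilyl)oxy]prop-2-yn-1-yl}isochromane | COCOc1c(CC#CO[Si](C(C)C)(C(C)C)C(C)C)c(OCOC)c(C)c2c1CO[C@H](C)[C@H]2C | intermediate
33 | 2-[(2R,3S)-6-methoxy-2,3-dimethyl-3,6-dihydro-2H-pyran-4-yl]prop-1-en-1-one (vinylketene) | CC(=C=O)C1=CC(OC)O[C@H](C)[C@H]1C | intermediate (not isolated)
34 | 2-(arylmethyl)-4-(dihydropyranyl)-4-methyl-3-(triisopropylsilyloxy)cyclobut-2-en-1-one | O=C1C(Cc2c(OCOC)c(C)c3c(c2OCOC)CO[C@H](C)[C@H]3C)=C(O[Si](C(C)C)(C(C)C)C(C)C)C1(C)C4=CC(OC)O[C@H](C)[C@H]4C | intermediate (not isolated)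
35 | 2-(arylmethyl)-4-(dihydropyranyl)-3-(triisopropylsilyloxy)penta-1,3-dien-1-one (dienylketene) | O=C=C(Cc2c(OCOC)c(C)c3c(c2OCOC)CO[C@H](C)[C@H]3C)C(O[Si](C(C)C)(C(C)C)C(C)C)=C(C)C1=CC(OC)O[C@H](C)[C@H]1C | intermediate (not isolated)
36 | 8a-H cyclohexa-2,4-dienone tautomer of 37 | O=C1C(Cc2c(OCOC)c(C)c3c(c2OCOC)CO[C@H](C)[C@H]3C)=C(O[Si](C(C)C)(C(C)C)C(C)C)C(C)=C4C1C(OC)O[C@H](C)[C@H]4C | intermediate (not isolated)
37 | (3R,4S)-7-{[(3R,4S)-6,8-bis(methoxymethoxy)-3,4,5-trimethylisochroman-7-yl]methyl}-1-methoxy-3,4,5-trimethyl-6-[(triisopropylsilyl)oxy]isochroman-8-ol | Oc1c(Cc2c(OCOC)c(C)c3c(c2OCOC)CO[C@H](C)[C@H]3C)c(O[Si](C(C)C)(C(C)C)C(C)C)c(C)c4c1C(OC)O[C@H](C)[C@H]4C | intermediate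
38 | (3R,4S)-7-{[(3R,4S)-6,8-bis(methoxymethoxy)-3,4,5-trimethylisochroman-7-yl]methyl}-6-hydroxy-3,4,5-trimethyl-3,4-dihydro-8H-isochromen-8-one | CC1=C2C(=CO[C@H](C)[C@H]2C)C(=O)C(Cc2c(OCOC)c(C)c3c(c2OCOC)CO[C@H](C)[C@H]3C)=C1O | intermediate (not isolated)
39 | dicitrinone I, (3R,4S)-7-{[(3R,4S)-6,8-dihydroxy-3,4,5-trimethylisochroman-7-yl]methyl}-6-hydroxy-3,4,5-trimethyl-3,4-dihydro-8H-isochromen-8-one | CC1=C2C(=CO[C@H](C)[C@H]2C)C(=O)C(Cc2c(O)c(C)c3c(c2O)CO[C@H](C)[C@H]3C)=C1O | target

**Step count**

Total: 20 steps. Longest linear sequence: 13 steps (steps 8–18, 19, 20, from 14); the left branch is 7 steps before the union.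

**Steps most likely to fail**

Step 19. The aryl chromophore of 32 may compete for light so that the Wolff rearrangement is inefficient, the fully substituted ketene may add too slowly and dimerise, or the ketene may acylate the product phenol. The fallback sets out from 24 and comes back at 39, and it joins two preformed units at the methylene carbon instead of building the ring. One portion of 24 is aminomethylated at its only free aromatic position with dimethyl(methylidene)ammonium iodide to give the Mannich base (3R,4S)-7-[(dimethylamino)methyl]-3,4,5-trimethylisochromane-6,8-diol F1. A second portion of 24 is dehydrogenated with DDQ in dioxane to the quinone methide (3R,4S)-6-hydroxy-3,4,5-trimethyl-3,4-dihydro-8H-isochromen-8-one F2. Heating F1 with F2 in toluene should release dimethylamine from F1 to give the ortho-quinone methide (3R,4S)-6-hydroxy-3,4,5-trimethyl-7-methylidene-3,4-dihydro-1H-isochromen-8(7H)-one F3. F3 is captured in a Michael addition by C7 of F2, the carbon between its two oxygenated carbons, to give 39.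

Step 18. The base may deprotonate the benzylic–propargylic CH2 and isomerise the alkyne to the allene, and the ynolate may be silylated on carbon instead of oxygen. The fallback sets out from 25 and comes back at 32 by ester homologation instead of acetylide oxidation. 25 is lithiated as in step 16 and transmetalated with ZnCl2 to the arylzinc chloride F4. Negishi coupling of F4 with ethyl bromoacetate under Pd(PPh3)4 catalysis gives ethyl 2-[(3R,4S)-6,8-bis(methoxymethoxy)-3,4,5-trimethylisochroman-7-yl]acetate F5. Kowalski ester homologation follows: LiCHBr2 (from CH2Br2 and lithium 2,2,6,6-tetramethylpiperidide, −78 °C) gives 1,1-dibromo-3-[(3R,4S)-6,8-bis(methoxymethoxy)-3,4,5-trimethylisochroman-7-yl]propan-2-one F6 as its enolate. n-BuLi (−78 → 0 °C) then triggers bromine–lithium exchange and 1,2-shift of the arylmethyl group to ynolate 31, and i-Pr3SiOTf gives 32.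

Step 6. Proton exchange between the enolate and the product may lead to double methylation, and deprotonation at the γ (acetal) carbon may compete and expel methoxide. The fallback sets out from 6 and comes back at 10, and it brings in the whole propionyl group as an acyl anion equivalent, so steps 5 and 6 are both replaced. 2-Ethyl-2-lithio-1,3-dithiane (from 2-ethyl-1,3-dithiane and n-BuLi) adds to the carbonyl group of 6 to give (2R,3R)-4-(2-ethyl-1,3-dithian-2-yl)-2,3-dimethyl-3,4-dihydro-2H-pyran-4-ol F7. CSA in MeOH effects the same allylic transposition as in step 5 to give 2-ethyl-2-[(2R,3S)-6-methoxy-2,3-dimethyl-3,6-dihydro-2H-pyran-4-yl]-1,3-dithiane F8. Alkylative hydrolysis of F8 (MeI, CaCO3, MeCN/H2O) gives 10.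

**Further compounds**

F1 | step 19 | (3R,4S)-7-[(dimethylamino)methyl]-3,4,5-trimethylisochromane-6,8-diol | CN(C)Cc1c(O)c(C)c2c(c1O)CO[C@H](C)[C@H]2C
F2 | step 19 | (3R,4S)-6-hydroxy-3,4,5-trimethyl-3,4-dihydro-8H-isochromen-8-one | CC1=C2C(=CO[C@H](C)[C@H]2C)C(=O)C=C1O
F3 | step 19 | (3R,4S)-6-hydroxy-3,4,5-trimethyl-7-methylidene-3,4-dihydro-1H-isochromen-8(7H)-one | C=C1C(O)=C(C)C2=C(C1=O)CO[C@H](C)[C@H]2C
F4 | step 18 | [(3R,4S)-6,8-bis(methoxymethoxy)-3,4,5-trimethylisochroman-7-yl]zinc chloride | Cl[Zn]c1c(OCOC)c(C)c2c(c1OCOC)CO[C@H](C)[C@H]2C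
F5 | step 18 | ethyl 2-[(3R,4S)-6,8-bis(methoxymethoxy)-3,4,5-trimethylisochroman-7-yl]acetate | CCOC(=O)Cc1c(OCOC)c(C)c2c(c1OCOC)CO[C@H](C)[C@H]2C
F6 | step 18 | 1,1-dibromo-3-[(3R,4S)-6,8-bis(methoxymethoxy)-3,4,5-trimethylisochroman-7-yl]propan-2-one | BrC(Br)C(=O)Cc1c(OCOC)c(C)c2c(c1OCOC)CO[C@H](C)[C@H]2C
F7 | step 6 | (2R,3R)-4-(2-ethyl-1,3-dithian-2-yl)-2,3-dimethyl-3,4-dihydro-2H-pyran-4-ol | CCC1(SCCCS1)C2(O)C=CO[C@H](C)[C@H]2C
F8 | step 6 | 2-ethyl-2-[(2R,3S)-6-methoxy-2,3-dimethyl-3,6-dihydro-2H-pyran-4-yl]-1,3-dithiane | CCC1(SCCCS1)C2=CC(OC)O[C@H](C)[C@H]2C
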